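**Retrosynthetic overview**
1. The two ester C–O bonds are made last: the angelate at C-8 and the 4-hydroxybenzoate at C-4. The C-8 oxygen comes from allylic oxidation and 1,2-reduction of the ferutinin-type alkene.
2. Key disconnection: seven-membered ring B is made by a one-carbon ring expansion of a trans-hydrindenone. An alkenyl carbon undergoes a 1,2-shift onto a CH2 unit delivered by Me3SiCHN2.
3. The six-membered precursor ring comes from ring-closing metathesis of an allyl arm (on C-8a) and a 2-methylallyl alcohol arm (on C-3a).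
4. Both arms, the angular methyl and the isopropyl carbinol are placed on five-membered ring A, bought as 3-methoxycyclopent-2-enone.
5. Ring order: A (bought), then the six-membered carbocycle (metathesis), then seven-membered ring B (ring expansion).

Assumption: 1, 2, 5, 6, 9, 13, 18, 20 and 26 are bought; positions follow the azulene numbering of the target (C-3 carbinol, C-3a ring-fusion CH, C-4 benzoate carbon, C-8 angelate carbon, C-8a quaternary carbon); the carbinol centre made in step 2 is drawn as the anti-aldol isomer and is erased in step 5.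

**Step 1**
Reactants: 1 3-methoxycyclopent-2-en-1-one; 2 allylmagnesium bromide
Product: 4 3-allylcyclopent-2-en-1-one, via bromomagnesium alkoxide 3 (not isolated)
Conditions: THF, 0 °C; then 1 M HCl, 0 °C to rt
Reagents that add atoms: water, O
Why: 1,2-Addition of the Grignard reagent to the vinylogous ester, then acid hydrolysis with loss of methanol, transposes the carbonyl (Stork–Danheiser enone synthesis), and no stereocentre is formed.

**Step 2**
Reactants: 4 3-allylcyclopent-2-en-1-one; 5 trimethylaluminium; 6 methacrolein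
Product: 8 (2S,3R)-3-allyl-2-[(1R)-1-hydroxy-2-methylprop-2-en-1-yl]-3-methylcyclopentan-1-one, via aluminium enolate 7 (not isolated)
Conditions: 5 (1.5 equiv), Cu(OTf)2 (5 mol %), chiral sulfonate-bearing imidazolinium NHC precursor (5 mol %), THF, −30 °C; then 6, −78 °C; aq Rochelle salt
Reagents that add atoms: none
Why: Copper-catalysed enantioselective conjugate addition of methyl sets the quaternary centre C-8a (ligand enantiomer chosen for R), and the regiodefined enolate 7 undergoes aldol addition to 6 anti to the larger allyl group, which places the new chain cis to the methyl group (C-3a).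

**Step 3**
Reactants: 8 keto alcohol; 9 isopropylmagnesium chloride
Product: 10 (1R,2S,3R)-3-allyl-2-[(1R)-1-hydroxy-2-methylprop-2-en-1-yl]-3-methyl-1-(propan-2-yl)cyclopentan-1-ol
Conditions: 9 (3 equiv), LaCl3·2LiCl (1 equiv), THF, −78 to −20 °C; aq NH4Cl
Reagents that add atoms: none
Why: Lanthanide-assisted Grignard 1,2-addition suppresses enolisation and retro-aldol cleavage and occurs anti to the neighbouring C-2 chain, so the tertiary hydroxyl (C-3, R) ends up cis to that chain and to the methyl group.

**Step 4**
Reactants: 10 triene diol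
Product: 11 (3R,3aS,4R,7aR)-5,7a-dimethyl-3-(propan-2-yl)-2,3,3a,4,7,7a-hexahydro-1H-indene-3,4-diol
Conditions: second-generation Hoveyda–Grubbs catalyst (5 mol %), toluene (5 mM), 80 °C
Reagents that add atoms: none
Why: Ring-closing olefin metathesis joins the two trans-disposed arms to a trisubstituted cyclohexene and gives the trans-hydrindene without touching a stereocentre.

**Step 5**
Reactants: 11 hydrindene diol
Product: 12 (3R,3aR,7aR)-3-hydroxy-5,7a-dimethyl-3-(propan-2-yl)-1,2,3,3a,7,7a-hexahydro-4H-inden-4-one
Conditions: MnO2 (20 equiv), CH2Cl2, rt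
Reagents that add atoms: none
Why: Selective oxidation of the allylic secondary alcohol under neutral conditions leaves the tertiary alcohol untouched and does not epimerise the ring-fusion CH.

**Step 6 (key step)**
Reactants: 12 hydrindenone; 13 (trimethylsilyl)diazomethane; 5 trimethylaluminium
Product: 16 (3R,3aR,8aR)-3-hydroxy-6,8a-dimethyl-3-(propan-2-yl)-2,3,3a,5,8,8a-hexahydroazulen-4(1H)-one, via aluminium alkoxide 14 (not isolated), via alpha-silyl ketone 15 (not isolated)
Conditions: 5 (1.1 equiv), CH2Cl2, −78 °C; 13 (1.5 equiv), −78 to −20 °C; 1 M HCl/THF, 0 °C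
Reagents that add atoms: none
Why: Proposed new method: Me3Al turns the tertiary hydroxyl into a dimethylaluminium alkoxide that chelates and activates only the neighbouring enone carbonyl, Me3SiCHN2 adds there from the convex face, and in the betaine the C–N2 bond can lie antiperiplanar only to the flat C(sp2)–C(O) bond because the Me3Si group avoids the crowded ring-fusion carbon, so the alkenyl carbon (helped by its pi bond) makes the 1,2-shift with loss of N2 and gives the seven-membered beta,gamma-enone after acidic protodesilylation with all three stereocentres intact; the closest known reaction type is the Lewis-acid-promoted diazoalkane homologation of cycloalkanones (Büchner–Curtius–Schlotterbeck, Tiffeneau–Demjanov type), which has not been shown as an alkoxide-directed, alkenyl-selective insertion on a beta-hydroxy alpha-methyl enone.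

**Step 7**
Reactants: 16 hydroazulenone
Product: 17 (3R,3aS,4S,8aR)-6,8a-dimethyl-3-(propan-2-yl)-1,2,3,3a,4,5,8,8a-octahydroazulene-3,4-diol
Conditions: Me4NBH(OAc)3 (5 equiv), MeCN/AcOH 1:1, −25 °C
Reagents that add atoms: none
Why: In the Evans–Saksena hydroxyl-directed reduction the borohydride bound to the tertiary hydroxyl delivers hydride from that face and gives the 1,3-anti diol (C-4, S), while the cold acidic medium leaves the beta,gamma-alkene in place.

**Step 8**
Reactants: 18 4-bromophenol
Product: 19 (4-bromophenoxy)(tert-butyl)dimethylsilane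
Conditions: TBSCl, imidazole, DMF, rt
Reagents that add atoms: tert-butyldimethylsilyl chloride, CC(C)(C)[Si](C)(C)Cl
Why: Standard silylation masks the phenol for the lithiation and for the two later acylations.

**Step 9**
Reactants: 19 aryl bromide; 20 carbon dioxide
Product: 22 4-[(tert-butyldimethylsilyl)oxy]benzoic acid, via aryllithium 21 (not isolated)
Conditions: n-BuLi (1.05 equiv), THF, −78 °C; 20 (gas); cold 1 M HCl
Reagents that add atoms: none
Why: Bromine–lithium exchange followed by carboxylation builds the benzoic acid carbon.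

**Step 10**
Reactants: 17 diol; 22 silyl-protected acid
Product: 23 ferutinin tert-butyldimethylsilyl ether, (3R,3aS,4S,8aR)-configured C-4 ester
Conditions: 22 (1.5 equiv), DCC, DMAP, CH2Cl2, rt
Reagents that add atoms: none
Why: Steglich esterification acylates only the secondary C-4 hydroxyl because the tertiary C-3 hydroxyl is inert under these conditions.

**Step 11**
Reactants: 23 silyl ferutinin
Product: 24 8-oxo derivative of 23, (3R,3aS,4S,8aS)-configured enone
Conditions: Rh2(cap)4 (1 mol %), t-BuOOH (70 % aq, 10 equiv), 1,2-dichloroethane, 40 °C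
Reagents that add atoms: tert-butyl hydroperoxide, CC(C)(C)OO
Why: In this radical allylic C–H oxidation the C-8 methylene gives the best stabilised (secondary/tertiary) allyl radical while the C-5 methylene is deactivated by the neighbouring acyloxy group, the same bias that takes homoallylic steroid esters to their 7-ketones.

**Step 12**
Reactants: 24 enone
Product: 25 8-hydroxy derivative of 23, (3R,3aS,4S,8S,8aS)-configured allylic alcohol
Conditions: NaBH4, CeCl3·7H2O, MeOH, −78 to 0 °C
Reagents that add atoms: none
Why: In the Luche 1,2-reduction hydride attacks the face opposite the angular methyl group, so the C-8 hydroxyl (S) ends up cis to that methyl and both esters survive.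

**Step 13**
Reactants: 25 allylic alcohol; 26 angelic acid
Product: 28 silyl-protected target, via mixed anhydride 27 (not isolated)
Conditions: 26, 2,4,6-trichlorobenzoyl chloride, Et3N, toluene, rt; then 25, 80 °C
Reagents that add atoms: none
Why: Yamaguchi-type mixed-anhydride acylation without DMAP keeps the Z geometry of the angelate and reaches only the secondary C-8 hydroxyl.

**Step 14**
Reactants: 28 silyl-protected target
Product: 29 target, [(3R,3aS,4S,8S,8aS)-3-hydroxy-6,8a-dimethyl-8-[(Z)-2-methylbut-2-enoyl]oxy-3-(propan-2-yl)-1,2,3a,4,5,8-hexahydroazulen-4-yl] 4-hydroxybenzoate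
Conditions: Bu4NF, AcOH, THF, 0 °C
Reagents that add atoms: none
Why: Buffered fluoride cleaves the labile aryl silyl ether without hydrolysing either ester or isomerising the angelate.

**Compound list**
1 | 3-methoxycyclopent-2-en-1-one | COC1=CC(=O)CC1 | starting material
2 | allylmagnesium bromide | C=CC[Mg]Br | starting material
3 | bromomagnesium 1-allyl-3-methoxycyclopent-2-en-1-olate | C=CCC1(O[Mg]Br)C=C(OC)CC1 | intermediate
4 | 3-allylcyclopent-2-en-1-one | C=CCC1=CC(=O)CC1 | intermediate
5 | trimethylaluminium | C[Al](C)C | starting material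
6 | methacrolein | CC(=C)C=O | starting material
7 | dimethylaluminium (R)-3-allyl-3-methylcyclopent-1-en-1-olate | C[Al](C)OC1=C[C@@](C)(CC=C)CC1 | intermediate
8 | (2S,3R)-3-allyl-2-[(1R)-1-hydroxy-2-methylprop-2-en-1-yl]-3-methylcyclopentan-1-one | O=C1CC[C@](C)(CC=C)[C@H]1[C@@H](O)C(C)=C | intermediate
9 | isopropylmagnesium chloride | CC(C)[Mg]Cl | starting material
10 | (1R,2S,3R)-3-allyl-2-[(1R)-1-hydroxy-2-methylprop-2-en-1-yl]-3-methyl-1-(propan-2-yl)cyclopentan-1-ol | CC(C)[C@]1(O)CC[C@](C)(CC=C)[C@H]1[C@@H](O)C(C)=C | intermediate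
11 | (3R,3aS,4R,7aR)-5,7a-dimethyl-3-(propan-2-yl)-2,3,3a,4,7,7a-hexahydro-1H-indene-3,4-diol | CC(C)[C@]1(O)CC[C@]2(C)CC=C(C)[C@H](O)[C@@H]12 | intermediate
12 | (3R,3aR,7aR)-3-hydroxy-5,7a-dimethyl-3-(propan-2-yl)-1,2,3,3a,7,7a-hexahydro-4H-inden-4-one | CC(C)[C@]1(O)CC[C@]2(C)CC=C(C)C(=O)[C@@H]12 | intermediate
13 | (trimethylsilyl)diazomethane | C[Si](C)(C)C=[N+]=[N-] | starting material
14 | dimethylaluminium alkoxide of 12 | CC(C)[C@]1(O[Al](C)C)CC[C@]2(C)CC=C(C)C(=O)[C@@H]12 | intermediate
15 | 5-(trimethylsilyl) derivative of 16 (C-5 epimers) | CC(C)[C@]1(O)CC[C@]2(C)CC=C(C)C([Si](C)(C)C)C(=O)[C@@H]12 | intermediate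
16 | (3R,3aR,8aR)-3-hydroxy-6,8a-dimethyl-3-(propan-2-yl)-2,3,3a,5,8,8a-hexahydroazulen-4(1H)-one | CC(C)[C@]1(O)CC[C@]2(C)CC=C(C)CC(=O)[C@@H]12 | intermediate
17 | (3R,3aS,4S,8aR)-6,8a-dimethyl-3-(propan-2-yl)-1,2,3,3a,4,5,8,8a-octahydroazulene-3,4-diol | C1C=C(C)C[C@H](O)[C@@H]2[C@]1(C)CC[C@@]2(O)C(C)C | intermediate
18 | 4-bromophenol | Oc1ccc(Br)cc1 | starting material
19 | (4-bromophenoxy)(tert-butyl)dimethylsilane | CC(C)(C)[Si](C)(C)Oc1ccc(Br)cc1 | intermediate
20 | carbon dioxide | O=C=O | starting material
21 | 4-[(tert-butyldimethylsilyl)oxy]phenyllithium | CC(C)(C)[Si](C)(C)Oc1ccc([Li])cc1 | intermediate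
22 | 4-[(tert-butyldimethylsilyl)oxy]benzoic acid | CC(C)(C)[Si](C)(C)Oc1ccc(cc1)C(=O)O | intermediate
23 | ferutinin tert-butyldimethylsilyl ether | C1C=C(C)C[C@H](OC(=O)c2ccc(O[Si](C)(C)C(C)(C)C)cc2)[C@@H]2[C@]1(C)CC[C@@]2(O)C(C)C | intermediate
24 | 8-oxoferutinin tert-butyldimethylsilyl ether | O=C1C=C(C)C[C@H](OC(=O)c2ccc(O[Si](C)(C)C(C)(C)C)cc2)[C@@H]2[C@]1(C)CC[C@@]2(O)C(C)C | intermediate
25 | (8S)-8-hydroxyferutinin tert-butyldimethylsilyl ether | O[C@H]1C=C(C)C[C@H](OC(=O)c2ccc(O[Si](C)(C)C(C)(C)C)cc2)[C@@H]2[C@]1(C)CC[C@@]2(O)C(C)C | intermediate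
26 | angelic acid | C/C=C(/C)C(=O)O | starting material
27 | angelic 2,4,6-trichlorobenzoic anhydride | C/C=C(/C)C(=O)OC(=O)c1c(Cl)cc(Cl)cc1Cl | intermediate
28 | tert-butyldimethylsilyl ether of the target | C/C=C(/C)C(=O)O[C@H]1C=C(C)C[C@H](OC(=O)c2ccc(O[Si](C)(C)C(C)(C)C)cc2)[C@@H]2[C@]1(C)CC[C@@]2(O)C(C)C | intermediate
29 | CNP0273650.10 | C/C=C(/C)C(=O)O[C@H]1C=C(C)C[C@H](OC(=O)c2ccc(O)cc2)[C@@H]2[C@]1(C)CC[C@@]2(O)C(C)C | target

**Step count**
Total step count: 14. Longest linear sequence: 12 (steps 1–7 and 10–14).

**Steps most likely to fail**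

Step 2. The aluminium enolate may add sluggishly to 6, or with poor facial control. The fallback sets out from 4. The same conjugate methylation is run but 7 is quenched with Et3SiOTf, and the enol ether (R)-[(3-allyl-3-methylcyclopent-1-en-1-yl)oxy]triethylsilane F1 is isolated. A separate BF3·OEt2-mediated Mukaiyama aldol addition to 6 (CH2Cl2, −78 °C) then returns to the route at 8.

Step 6, the new ring expansion. The ring-fusion carbon might migrate instead of the alkenyl carbon, or an epoxide or pyrazoline might form. The fallback uses known chemistry and sets out from 12. Deconjugative alpha-alkylation of the extended dienolate (KOtBu, 2.2 equiv, THF/t-BuOH, then CH2I2) gives (3R,3aR,7aR)-3-hydroxy-5-(iodomethyl)-5,7a-dimethyl-3-(propan-2-yl)-1,2,3,3a,5,7a-hexahydro-4H-inden-4-one F2. A Dowd–Beckwith radical ring expansion follows (Bu3SnH, AIBN, benzene, 80 °C). In it the CH2 radical adds to the ketone, the cyclopropyloxy radical opens to the tertiary allyl radical, and hydrogen is taken up at C-8. This returns to the route at 16.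

Step 11. Oxidation may also occur at the C-6 methyl group or at C-5. The fallback sets out from 23. Wohl–Ziegler bromination (N-bromosuccinimide, AIBN, cyclohexane, reflux), as used for homoallylic steroid esters, gives 8-bromoferutinin tert-butyldimethylsilyl ether F3. Kornblum oxidation (DMSO, NaHCO3, 60 °C) converts it to the enone and returns to the route at 24.

**Further compounds**
F1 | step 2 | (R)-[(3-allyl-3-methylcyclopent-1-en-1-yl)oxy]triethylsilane | CC[Si](CC)(CC)OC1=C[C@@](C)(CC=C)CC1
F2 | step 6 | (3R,3aR,7aR)-3-hydroxy-5-(iodomethyl)-5,7a-dimethyl-3-(propan-2-yl)-1,2,3,3a,5,7a-hexahydro-4H-inden-4-one | CC(C)[C@]1(O)CC[C@]2(C)C=CC(C)(CI)C(=O)[C@@H]12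
F3 | step 11 | 8-bromoferutinin tert-butyldimethylsilyl ether | BrC1C=C(C)C[C@H](OC(=O)c2ccc(O[Si](C)(C)C(C)(C)C)cc2)[C@@H]2[C@]1(C)CC[C@@]2(O)C(C)C
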